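Decision: reckon this flask by the slow return of the isomer of the product, not by the first step.

starting material 0.10 M; catalyst 0.50 mM; time 25 s

- target and crystals together at 25 s, in percent of the starting material charged
- the change that raises the amount of target and crystals together at 25 s, in percent of the starting material charged most ("none" if none brings more than 2 percentage points) (cedar / oak / larch / none)
- amount of target and crystals together at 25 s, in percent of the starting material charged, after oak

    starting material + catalyst ⇌ target + catalyst, rate k1*[starting material]*[catalyst] forward; the back reaction follows from the equilibrium constant (K1 = 5.2, k1 = 770 M⁻¹ s⁻¹)
    isomer of the product ⇌ starting material (k2 = 0.11 s⁻¹)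
    target ⇌ isomer of the product (K3 = 0.47, k3 = 0.020 s⁻¹)
    crystals ⇌ target, rate k4*(cs4 - [target]) while solid is left; crystals form when [target] > cs4 (cs4 = 4.5 mM, k4 = 1.5 s⁻¹)

1. With the catalyst as charged, the first step is pseudo-first-order. Starting material goes to target at 0.385 s⁻¹ and to the isomer of the product at 0.269 s⁻¹. At that pace [target] passes 4.5 mM after 0.117 s, far sooner than 25 s, so crystals are taken as present through the run. The reckoning sets [target] at 4.5 mM, which is an assumption about the crystals and not a result.

2. Control changes hands early: the forward half-life of starting material, 1.8 s, is shorter than the 6.3 s of the isomer of the product. The isomer's return is therefore taken as the rate-limiting step. It goes straight to target at 0.0426 s⁻¹, or through starting material, of which a share 58.9% reaches target. Together these give 0.107 s⁻¹, the drain constant: the rate constant at which the isomer pool empties into target.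

3. With [target] at 4.5 mM, the end pool holds 2.98% of the charge. The excess over it shrinks to the fraction 6.84% by 25 s. Starting that excess from the whole charge gives the low end of the bracket, 90.2%. Starting it from the diverted share gives the high end, 94.2%. Both ends are estimates under the assumption of step 1.

4. Oak raises the drain constant to 0.124 s⁻¹, which gives the bracket 92.5% to 95.9%. Cedar doubles the solubility and with it the end pool, and the dissolution coefficient doubled by larch does not enter the drain constant. The choice is oak.

The forecast gives 92.2%, oak and 95.2%, inside both brackets, from “The crystals keep dissolved target pinned near 4.5 mM, so the system is linear once solid appears.” Its slow eigenvalue, 0.095 s⁻¹, differs from the drain constant above.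

The flask gives 92.2%, and 95.2% after oak, a gain of 3 percentage points; cedar brings −2.7 points and larch 0.34 points.

In this flask the excess pool reads 15.9% at 12.5 s. The drain constant carries that to 4.17% at 25 s, where the readings give 4.86%. The neighbouring flask, with 0.0020 M of catalyst, has a forward constant of 1.54 s⁻¹ and so a drain constant of 0.136 s⁻¹. Its bracket runs from 93.7% to 96.5%. That neighbouring flask gives 96.3%.

All constants stand for no real mixture; the rest is arithmetic.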